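## Assumption
The target is the trans-(2R,3R) 2-aryl-3-hydroxymethyl-1,4-benzodioxane flavonolignan (selgin 3′,4′-dioxygen bridged to a sinapyl-derived C3 unit), exactly as in the SMILES. The aryl benzyl ethers are assumed removable by Pd/C hydrogenolysis without cleaving the benzodioxane Cα–O bond.

## Retrosynthetic overview
1. Palstatin ⇐ global debenzylation of a tetra-O-benzyl flavone ⇐ I2/DMSO oxidative cyclisation of a 2′-hydroxychalcone ⇐ Claisen–Schmidt of a benzodioxane aldehyde with bis-O-benzyl phloroacetophenone (the A/C rings are built last).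
2. The dioxane ring is closed by a proposed new DDQ dehydrogenative benzylic C(sp3)–H etherification of the free 3′-phenol onto the syringyl CH2. This sets C2 (trans to C3) with C3 already fixed.
3. The C3 (Cβ) stereocentre comes from (R)-benzyl glycidyl ether: Cu-catalysed ArMgBr opening at the terminal carbon, then Mitsunobu inversion onto the 4-OH of 5-bromovanillin.
4. The 4′-O on C3 and 3′-O on C2 regiochemistry is fixed by the bromide in 5-bromovanillin, which is converted to OH late by Miyaura borylation and oxidation.

## Route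

**Step 1**
Reactants: 1 (4-bromo-2,6-dimethoxyphenol); 2 (benzyl bromide)
Product: 3 (2-(benzyloxy)-5-bromo-1,3-dimethoxybenzene)
Conditions: BnBr, K2CO3, DMF, rt, 12 h
Reagents that add atoms: benzyl bromide, BrCc1ccccc1
Why: Williamson ether synthesis protects the syringyl 4-OH as a benzyl ether, which is removed at the end with the other benzyls.

**Step 2**
Reactants: 3 (2-(benzyloxy)-5-bromo-1,3-dimethoxybenzene); 4 ((R)-benzyl glycidyl ether)
Product: 5 ((2R)-1-(benzyloxy)-3-[4-(benzyloxy)-3,5-dimethoxyphenyl]propan-2-ol)
Conditions: (i) 3, Mg, THF, reflux; (ii) CuI (10 mol%), 4, THF, −20 °C → rt; aq. NH4Cl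
Reagents that add atoms: none (Mg and Cu leave; the aryl group comes from 3)
Why: Cu-catalysed Grignard opening of a terminal epoxide at the unhindered CH2 does not touch the carbinol centre, so the (R) configuration is carried into 5. The CIP priority order O > CH2OBn > CH2Ar > H is unchanged, so the descriptor stays R.

**Step 3**
Reactants: 5 ((2R)-alcohol); 6 (5-bromovanillin, 3-bromo-4-hydroxy-5-methoxybenzaldehyde)
Product: 7 (3-bromo-4-{[(2S)-1-(benzyloxy)-3-(4-benzyloxy-3,5-dimethoxyphenyl)propan-2-yl]oxy}-5-methoxybenzaldehyde)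
Conditions: ADDP, PBu3, toluene/THF, 0 °C → 40 °C, 16 h
Reagents that add atoms: none (the phosphine oxide and hydrazide leave)
Why: Mitsunobu etherification of the acidic, p-formyl phenol proceeds by SN2 at the secondary carbinol, inverting the (R)-alcohol to the (S)-ether. After ring closure the two carbon arms swap CIP priority (the CH2Ar arm becomes CH(O)Ar and outranks CH2OR), so this centre becomes (R) at C3 of palstatin. The ring Br marks the future 3′-O.

**Step 4**
Reactants: 7 (aryl bromide); 8 (bis(pinacolato)diboron)
Product: 9 (3-(pinacolboryl)-4-{[(2S)-1-(benzyloxy)-3-(4-benzyloxy-3,5-dimethoxyphenyl)propan-2-yl]oxy}-5-methoxybenzaldehyde)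
Conditions: B2pin2, Pd(dppf)Cl2 (5 mol%), KOAc, 1,4-dioxane, 90 °C, 6 h
Reagents that add atoms: B2pin2, CC1(C)OB(OC1(C)C)B1OC(C)(C)C(C)(C)O1
Why: Miyaura borylation of an aryl bromide tolerates the aldehyde, the benzyl ethers and the ether-bearing stereocentre.

**Step 5**
Reactants: 9 (aryl pinacolboronate); 10 (sodium perborate, NaBO3·4H2O)
Product: 11 (3-hydroxy-4-{[(2S)-1-(benzyloxy)-3-(4-benzyloxy-3,5-dimethoxyphenyl)propan-2-yl]oxy}-5-methoxybenzaldehyde)
Conditions: 10 (3 equiv), THF/H2O 1:1, rt, 1–2 h
Reagents that add atoms: sodium perborate (peroxide oxygen source; the oxygen ends up as the phenol OH), [Na+].[Na+].O[B-]1(O)OO[B-](O)(O)OO1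
Why: Perborate is a mild H2O2 equivalent, so it oxidises the C–B bond of the boronate (oxidative deborylation via 1,2-aryl shift) to the free 3′-phenol with retention at carbon. The short reaction time, rt and near-neutral medium avoid Dakin or acid-forming oxidation of the aldehyde and avoid strongly basic conditions.

**Step 6 (key step)**
Reactants: 11 (phenol aldehyde)
Product: 12 ((2R,3R)-3-(benzyloxymethyl)-2-(4-benzyloxy-3,5-dimethoxyphenyl)-5-methoxy-2,3-dihydro-1,4-benzodioxine-7-carbaldehyde, trans)
Conditions: DDQ (1.3 equiv), 4 Å MS, ClCH2CH2Cl, 0 → 40 °C, Ar, 6 h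
Reagents that add atoms: none (DDQ leaves as DDQH2)
Why: Proposed new method: DDQ abstracts hydride from the p-alkoxybenzylic CH2 (Cα–H2) of the syringyl ring to give a p-alkoxybenzyl cation (quinone-methide-oxonium type). The tethered 3′-OH traps it in a 6-exo closure to form the O–Cα bond, giving the 2-aryl-1,4-benzodioxane. Cβ is untouched and fixes the facial bias of the closure. Ionisation of the product is reversible under the DDQH2/acid conditions, so the trans diequatorial (2R,3R) isomer is thermodynamically favoured. The formyl-bearing ring is electron-poor and is not oxidised. The closest known reactions are Floreancig-type DDQ oxidative cyclisations of p-alkoxybenzyl ethers and DDQ benzylic C–H etherifications to chromans; this has not been shown for β-aryloxy substrates to make 2-aryl-benzodioxanes.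

**Step 7**
Reactants: 13 (2′,4′,6′-trihydroxyacetophenone); 2 (benzyl bromide)
Product: 14 (1-[2-hydroxy-4,6-bis(benzyloxy)phenyl]ethan-1-one)
Conditions: BnBr (2.1 equiv), K2CO3, acetone, reflux, 10 h
Reagents that add atoms: benzyl bromide, BrCc1ccccc1
Why: The 2′-OH is H-bonded to the carbonyl and stays unalkylated, so Williamson benzylation occurs selectively at the 4′- and 6′-OH groups.

**Step 8**
Reactants: 12 (benzodioxane aldehyde); 14 (acetophenone)
Product: 15 ((E)-chalcone)
Conditions: 50% aq. KOH, EtOH/THF, rt, 48 h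
Reagents that add atoms: none
Why: Claisen–Schmidt condensation gives the E-enone; the benzodioxane has no acidic α-H and no base-labile stereocentre, so the C2/C3 centres survive.

**Step 9**
Reactants: 15 (chalcone)
Product: 16 (tetra-O-benzyl flavone carrying the protected benzodioxane)
Conditions: I2 (0.2 equiv), DMSO, 110 °C, 3 h
Reagents that add atoms: none
Why: Iodine-catalysed oxidative cyclisation of a 2′-hydroxychalcone (oxa-Michael addition, then iodination and elimination, with DMSO reoxidising HI to I2) delivers the flavone and leaves the benzyl ethers intact.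

**Step 10**
Reactants: 16 (tetra-O-benzyl flavone)
Product: 17 (palstatin)
Conditions: H2 (1 atm), 10% Pd/C, THF/MeOH 1:1, rt, 24 h
Reagents that add atoms: none (H2 adds only hydrogen; toluene is lost)
Why: Hydrogenolysis removes all four O-benzyl groups (5-OBn, 7-OBn, syringyl 4-OBn and CH2OBn). No new stereocentre forms, and the trans (2R,3R) centres are untouched.

## Compound list
1 | 4-bromo-2,6-dimethoxyphenol | COc1cc(Br)cc(OC)c1O | starting material
2 | benzyl bromide | BrCc1ccccc1 | starting material
3 | 2-(benzyloxy)-5-bromo-1,3-dimethoxybenzene | COc1cc(Br)cc(OC)c1OCc1ccccc1 | intermediate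
4 | (R)-benzyl glycidyl ether | c1ccccc1COC[C@H]1CO1 | starting material
5 | (2R)-1-(benzyloxy)-3-[4-(benzyloxy)-3,5-dimethoxyphenyl]propan-2-ol | c1ccccc1COC[C@H](O)Cc1cc(OC)c(OCc2ccccc2)c(OC)c1 | intermediate
6 | 5-bromovanillin | COc1cc(C=O)cc(Br)c1O | starting material
7 | aryl ether aldehyde (S), aryl bromide | c1ccccc1COC[C@@H](Oc1c(Br)cc(C=O)cc1OC)Cc1cc(OC)c(OCc2ccccc2)c(OC)c1 | intermediate
8 | bis(pinacolato)diboron | CC1(C)OB(OC1(C)C)B1OC(C)(C)C(C)(C)O1 | starting material
9 | aryl Bpin aldehyde | c1ccccc1COC[C@@H](Oc1c(B2OC(C)(C)C(C)(C)O2)cc(C=O)cc1OC)Cc1cc(OC)c(OCc2ccccc2)c(OC)c1 | intermediate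
10 | sodium perborate (peroxoborate, NaBO3·4H2O) | [Na+].[Na+].O[B-]1(O)OO[B-](O)(O)OO1 | starting material
11 | 3-hydroxy aryl ether aldehyde | c1ccccc1COC[C@@H](Oc1c(O)cc(C=O)cc1OC)Cc1cc(OC)c(OCc2ccccc2)c(OC)c1 | intermediate
12 | trans-(2R,3R)-benzodioxane aldehyde | COc1cc([C@H]2Oc3cc(C=O)cc(OC)c3O[C@@H]2COCc2ccccc2)cc(OC)c1OCc1ccccc1 | intermediate
13 | 2′,4′,6′-trihydroxyacetophenone | CC(=O)c1c(O)cc(O)cc1O | starting material
14 | 2′-hydroxy-4′,6′-bis(benzyloxy)acetophenone | CC(=O)c1c(O)cc(OCc2ccccc2)cc1OCc1ccccc1 | intermediate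
15 | chalcone | COc1cc([C@H]2Oc3cc(/C=C/C(=O)c4c(O)cc(OCc5ccccc5)cc4OCc4ccccc4)cc(OC)c3O[C@@H]2COCc2ccccc2)cc(OC)c1OCc1ccccc1 | intermediate
16 | tetra-O-benzyl flavone | COc1cc([C@H]2Oc3cc(-c4cc(=O)c5c(OCc6ccccc6)cc(OCc6ccccc6)cc5o4)cc(OC)c3O[C@@H]2COCc2ccccc2)cc(OC)c1OCc1ccccc1 | intermediate
17 | palstatin | COc1cc([C@H]2Oc3cc(-c4cc(=O)c5c(O)cc(O)cc5o4)cc(OC)c3O[C@@H]2CO)cc(OC)c1O | target

## Totals
Total steps: 10. Longest linear sequence: 9 (steps 1–6, 8, 9, 10; step 7 is a parallel branch).

## Three steps most likely to fail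
1. **Step 6 (proposed new DDQ etherification).** Risks are phenol oxidation, E1 elimination to the enol ether, or a poor trans:cis ratio. Fallback (known chemistry, different approach): protect the aldehyde of 7 as its dimethyl acetal and oxidise the syringyl CH2 to the aryl ketone (DDQ, aq. dioxane). Reduce the ketone to the benzylic alcohol (NaBH4), then run the Miyaura borylation and perborate oxidation (steps 4–5 conditions) to unmask the 3′-phenol. Close the ring by intramolecular Mitsunobu (PPh3, DIAD), separate the trans isomer, and remove the acetal (PPTS, acetone/H2O) to give 12.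
2. **Step 3 (Mitsunobu of a 2,6-disubstituted phenol with a secondary alcohol).** Risks are elimination to the styrene and low conversion. Fallback: convert (R)-alcohol 5 to its nosylate and displace it with the preformed phenoxide of 6 (Cs2CO3, DMF, 50 °C). This is a sulfonate SN2 with inversion and no betaine-mediated elimination pathway.
3. **Step 10 (global hydrogenolysis).** Risks are incomplete removal of the primary O-benzyl group, hydrogenolysis of the benzylic Cα–O bond, and over-reduction of the flavone C2=C3. Fallback: BCl3 with pentamethylbenzene (cation scavenger) in CH2Cl2 at −78 °C, a Lewis-acid debenzylation that cleaves benzyl ethers without reduction.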